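## Structural features

The target is a 4→8 linked biflavonoid. An upper 3-deoxyflavan (rings A, C and B, with hydroxyls only at C7 and C4') is bonded through its C4 to C8 of a lower (−)-epigallocatechin unit (rings D, F and E). It has five stereocentres: upper C2 and C4, which are 1,3-related across ring C and cis (2S,4S), and lower C2 and C3, which are adjacent and cis (2R,3R). The fragile elements are the eight free hydroxyls (ring E is an air-sensitive pyrogallol), the two benzylic C2–O1 ether bonds, and the doubly benzylic C4–C8 bond to an electron-rich ring, which is acid-labile. The real difficulty is the crowded C4(sp3)–C8(aryl) junction, where C8 is flanked by O1 and the C7 oxygen of ring D. It is compounded by the need to control the absolute configuration at upper C2 and the 2,4-cis relation in a ring with no C3 oxygen to direct anything. Ring A is unsymmetrical (oxygen at C7, hydrogen at C5), so a construction through a ring A aryne needs a removable directing group at C5. The key step exploits the fact that the neighbouring ring A carbons C8a and C4a carry O1 and C4, the two ends of the O1–C2–C3–C4 chain of ring C. An aryne across C4a–C8a can therefore take up the hydroxyl oxygen and the ketone carbon of a preformed chiral β-hydroxy ketone.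

## Logic of the disconnections

**20 ⇒ 19.** The eight O–benzyl bonds and the C5–Cl bond are cut. All hydroxyls are masked by one group type that a single hydrogenolysis removes, and chlorine is the temporary director for the aryne step. This removes the oxidation-prone polyphenol from every earlier step. The demand is a hydrogenolysis that cleaves a hindered aryl chloride and eight benzyl ethers without opening the benzylic C2–O1 bonds.

**19 ⇒ 18.** The C4–H bond is traced back to a C4–OH bond. The tertiary carbinol is what carbonyl capture delivers directly, and its ionisation gives one planar, doubly benzylic cation from both C4 epimers. The C4 stereocentre therefore does not have to be controlled when the ring is made. The demand is hydride delivery to the face opposite the C2 aryl group under acid mild enough to spare the C2–O1 and C4–C8 bonds.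

**18 ⇒ 9 + 15.** The O1–C8a and C4–C4a bonds are cut. Both start from adjacent carbons of ring A, so ring A leaves as aryne 16 (made from 15), and the remainder is the open-chain β-hydroxy ketone 9 with C2 already in place. Ring C, the attachment of ring A and the crowded C4 quaternary centre all come from one convergent step. The demands are regioselective addition to the aryne (oxygen at C8a, carbanion at C4a as in 17), and ring closure that is faster than retro-aldol cleavage of 9 and faster than protonation of 17. The first is met by the C5 chlorine. The second is addressed by running in THF at low temperature and by benzylating the 3-hydroxyl so that 9 has only one hydroxyl.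

**9 ⇒ 6 + 7.** The C2–C3 bond is cut in the aldol sense. This is the β-hydroxy ketone retron and it sets upper C2, the only stereocentre of the upper unit that must be made with absolute control. The demand is reagent control in the aldol of a methyl ketone (through 8), since the lower-unit stereocentres are too remote to help.

**6 ⇒ 4 ⇒ 3 ⇒ 2 ⇒ 1.** The C8–acetyl bond is cut to an aryl anion (5) and an acetyl donor, then the C8–Br bond, then the six O–benzyl bonds. The chiral pool (1) supplies lower C2 and C3, and ring D is functionalised at its most nucleophilic position. The demands are C8-selective bromination and benzylation conditions that do not epimerise lower C2.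

**15 ⇒ 12 ⇒ 11 ⇒ 10.** The C–Si and O–Tf bonds are cut (through 14 and 13), then C–Br, then C–Cl. A retro-Brook sequence converts an ortho-bromophenol into the ortho-silyl triflate, and both halogens enter ortho to the hydroxyl of a para-blocked phenol. Chlorine is kept instead of bromine as the substituent beside the aryne because it polarises the aryne more strongly and is lost more slowly from the ortho-haloaryl anion 17. The demand is selective Br/Li exchange in the presence of chlorine.

## Other disconnections considered

**Alternative 1:** The cut is at upper C2–C3 and C4–C4a in one operation, with O1–C2 left for a later ring closure.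
- **Forward step.** The 8-vinyl derivative A1 (one vinylation from 4), aryl bromide A2 as ring A, and a photochemically generated α-methoxybenzyl radical would be joined with Ir[dF(CF3)ppy]2(dtbbpy)PF6 and NiBr2·glyme carrying a chiral bis(oxazoline). The radical adds to the CH2 terminus of A1, and the benzylic radical at C4 is captured by the arylnickel species, giving A3 with C4 set and the methoxy-bearing carbon as both epimers. Acid would then remove the MOM group, ionise the benzylic methyl ether and let the ring A phenol close ring C.
- **In favour.** Three pieces of similar size are joined in one step. The position of bromine in A2 fixes the ring A pattern, so no auxiliary chlorine is carried and removed; on this point it is better than the chosen plan. C4 is set by a catalyst and not by substrate-directed hydride delivery, which is at least equal in principle.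
- **Against.** The radical/nickel relay would operate at a benzylic carbon on a di-ortho-substituted arene and couple with an ortho-substituted aryl group, the most congested case of this reaction class. The lower-unit stereocentres could match or mismatch the catalyst. C2 would be formed last through a benzylic cation under thermodynamic control, in acid that also threatens the C4–C8 bond, whereas the chosen plan sets C2 with a reagent and never touches it again.
- **Comparison.** The longest linear sequences would be about equal, and the alternative would need fewer steps in total because no aryne precursor is made. The choice therefore rests on the security of C2 and the crowding at C4, not on length.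

**Alternative 2:** The cut removes ring D through the lower C8–C8a and C6–C7 bonds.
- **Forward step.** Heating cyclobutenone A5 with the 4-(silyloxyethynyl)flavan A4 would open A5 to a vinylketene, which adds the ynol ether; 4π opening, 6π closure and tautomerisation would give A6. A6 is a fully differentiated resorcinol with the upper flavan between hydroxyl and silyloxy and the cinnamyl chain next to the hydroxyl. Ring F would follow by asymmetric dihydroxylation of the cinnamyl alkene and cyclisation, with inversion at C3 to reach the cis series.
- **In favour.** The crowded C4–C8 bond is never made by a coupling at a hindered centre, because it is present from the start as the C(sp3)–C(sp) bond of A4; on steric demand this is better than the chosen plan. The regiochemistry of the hexasubstituted ring D follows from the pericyclic sequence, and the step needs neither acid, base nor metal.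
- **Against.** A4 is already a 2,4-cis flavan, so the upper-unit stereochemistry is moved into the precursor and not solved. The lower C2 and C3, which the chosen plan buys with 1, must be created and one of them inverted. The three ring D oxygens need three different protecting groups.
- **Comparison.** The mechanism is well understood and is the equal of the chosen key step in predictability. The route would be clearly longer, since ring F alone needs about five operations after the key step.

**Alternative 3:** The cut is the lower C4–C4a bond, so ring F is closed last on an upper flavan that already bears ring D.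
- **Forward step.** Sc(OTf)3 would activate the terminal epoxide of aryl ether A7. Ring D would attack the CH2 carbon through the position ortho to the ether oxygen (6-endo with respect to the epoxide), closing ring F and releasing the 3-hydroxyl in A8. One hydrogenolysis would then give 20.
- **In favour.** Epoxide–arene cyclisation onto an electron-rich ring is a reaction type with solid precedent, which the chosen key step lacks; on mechanistic security this step is the better one. The cis C2/C3 relation comes in with the epoxide and neither centre is touched. The end game is one step shorter than in the chosen plan.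
- **Against.** The step does not address the real problem. A7 presupposes the C4–C8 bond, the 2,4-cis upper flavan and a hindered secondary benzylic ether of a di-ortho-substituted phenol, all to be made by other means. Both lower-unit stereocentres must be made and not bought. The Lewis acid could ionise the benzylic C–O bond next to ring E or either flavan C2–O bond, and 5-exo opening at the internal epoxide carbon competes.
- **Comparison.** The overall sequence would be longer and would still need a separate solution for the upper unit.

Key step: step 9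

Remark on the structures: the lower unit of 9 carries six benzyl groups (five phenolic and the 3-O-benzyl), so it is a hexa-O-benzyl and not a penta-O-benzyl epigallocatechin residue; the 3-O-benzyl is needed because a free 3-hydroxyl would also add to the aryne.

Assumption on the aldol: the methyl-ketone enol borinate from (+)-Ipc2BCl is taken to attack the si face of the aldehyde (the reverse of the ethyl-ketone sense), which gives the (S)-carbinol; if the sense proved opposite, (−)-Ipc2BCl would be used with no other change.

## Route

**Step 1**
Reactants: 1 (−)-epigallocatechin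
Product: 2 5,7,3',4',5'-penta-O-benzyl-(−)-epigallocatechin (free 3-OH)
Conditions: BnBr (5.5 equiv), K2CO3, DMF, 0 °C → rt, argon
Reagents that add atoms: benzyl bromide BrCc1ccccc1
Why: Williamson etherification; carbonate deprotonates only the five phenols, so the secondary 3-hydroxyl stays free. Low temperature and exclusion of air should prevent C-benzylation, oxidation of the pyrogallol ring and epimerisation at C2.

**Step 2**
Reactants: 2 5,7,3',4',5'-penta-O-benzyl-(−)-epigallocatechin
Product: 3 3,5,7,3',4',5'-hexa-O-benzyl-(−)-epigallocatechin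
Conditions: NaH, BnBr, Bu4NI (cat.), THF–DMF, 0 °C → rt
Reagents that add atoms: benzyl bromide BrCc1ccccc1
Why: Williamson etherification of the secondary alkoxide. With all phenols capped, no quinone methide pathway is open, so C2 and C3 should be configurationally safe.

**Step 3**
Reactants: 3 3,5,7,3',4',5'-hexa-O-benzyl-(−)-epigallocatechin
Product: 4 8-bromo-hexa-O-benzyl-(−)-epigallocatechin
Conditions: NBS (1.0 equiv), CH2Cl2, −78 → 0 °C
Reagents that add atoms: N-bromosuccinimide O=C1CCC(=O)N1Br
Why: Electrophilic aromatic bromination; ring D with three oxygen donors is the most nucleophilic ring, and in 5,7-dialkoxyflavans C8 reacts before C6. One equivalent at low temperature should leave ring E untouched.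

**Step 4**
Reactants: 4 8-bromo-hexa-O-benzyl-(−)-epigallocatechin
Product: 6 8-acetyl-hexa-O-benzyl-(−)-epigallocatechin, via 8-lithio hexabenzyl ether 5 (not isolated)
Conditions: n-BuLi, THF, −78 °C; MeC(O)N(OMe)Me, −78 → 0 °C; aq. NH4Cl
Reagents that add atoms: N-methoxy-N-methylacetamide CC(=O)N(C)OC
Why: Bromine–lithium exchange followed by acylation with a Weinreb amide, whose chelated tetrahedral adduct prevents double addition. Benzyl ethers tolerate n-BuLi at −78 °C for the short time needed.

**Step 5**
Reactants: 6 8-acetyl-hexa-O-benzyl-(−)-epigallocatechin; 7 4-(benzyloxy)benzaldehyde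
Product: 9 (S)-3-[4-(benzyloxy)phenyl]-3-hydroxy-1-(hexa-O-benzyl-epigallocatechin-8-yl)propan-1-one, via enol diisopinocampheylborinate 8 (not isolated)
Conditions: (+)-Ipc2BCl, Et3N, Et2O, 0 °C; 7, −78 → −20 °C; H2O2, MeOH, pH 7 buffer, 0 °C
Reagents that add atoms: none
Why: Boron aldol of a methyl ketone through a closed transition state; the isopinocampheyl ligands on boron select the aldehyde face and so set the carbinol centre (future upper C2) as S. Selectivity of this reagent with methyl ketones is moderate, but the minor epimer is a diastereomer of 9 and should be removable by chromatography.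

**Step 6**
Reactants: 10 4-(benzyloxy)phenol
Product: 11 4-(benzyloxy)-2-chlorophenol
Conditions: SO2Cl2 (1.05 equiv), i-Bu2NH (cat.), toluene, 0 °C → rt
Reagents that add atoms: sulfuryl chloride O=S(=O)(Cl)Cl
Why: Amine-catalysed ortho-chlorination of a phenol; the para position is blocked and the hydroxyl directs more strongly than the benzyloxy group.

**Step 7**
Reactants: 11 4-(benzyloxy)-2-chlorophenol
Product: 12 4-(benzyloxy)-2-bromo-6-chlorophenol
Conditions: NBS (1.05 equiv), i-Pr2NH (cat.), CH2Cl2, 0 °C
Reagents that add atoms: N-bromosuccinimide O=C1CCC(=O)N1Br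
Why: Amine-catalysed ortho-bromination of a phenol at the only remaining position ortho to the hydroxyl.

**Step 8**
Reactants: 12 4-(benzyloxy)-2-bromo-6-chlorophenol
Product: 15 4-(benzyloxy)-2-chloro-6-(trimethylsilyl)phenyl trifluoromethanesulfonate, via aryl trimethylsilyl ether 13 (not isolated), via lithium 2-silylphenoxide 14 (not isolated)
Conditions: HMDS, THF, 65 °C, then evaporate; n-BuLi, THF, −78 °C; Tf2O, −78 → 0 °C
Reagents that add atoms: hexamethyldisilazane C[Si](C)(C)N[Si](C)(C)C; trifluoromethanesulfonic anhydride O=S(=O)(OS(=O)(=O)C(F)(F)F)C(F)(F)F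
Why: O-silylation, then Br/Li exchange (bromine reacts, chlorine does not) and retro-Brook 1,3-shift of silicon from oxygen to carbon, then O-triflation of the phenoxide. This is the standard one-flask route from ortho-bromophenols to ortho-silylaryl triflates.

**Step 9**
Reactants: 9 (S)-3-[4-(benzyloxy)phenyl]-3-hydroxy-1-(hexa-O-benzyl-epigallocatechin-8-yl)propan-1-one; 15 4-(benzyloxy)-2-chloro-6-(trimethylsilyl)phenyl trifluoromethanesulfonate
Product: 18 (2S)-7-(benzyloxy)-2-[4-(benzyloxy)phenyl]-5-chloro-4-(hexa-O-benzyl-epigallocatechin-8-yl)chroman-4-ol as both C4 epimers, via 5-(benzyloxy)-3-chlorobenzyne 16 (not isolated), via caesium aryl species 17 (not isolated)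
Conditions: CsF (4 equiv), 18-crown-6 (1 equiv), THF, 0 °C → rt; 15 (1.5 equiv) added in portions
Reagents that add atoms: none
Why: Proposed new method: fluoride removes the silyl group of 15 and triflate leaves, giving aryne 16; the hydroxyl oxygen of 9, activated as its fluoride-bridged caesium alkoxide, adds to the aryne carbon remote from chlorine (future C8a) and leaves the carbanion on the carbon next to chlorine (future C4a, species 17), which attacks the C4 ketone and gives 18 after protonation on work-up; the closest known reaction type is insertion of arynes into O–H bonds with intramolecular capture of the aryl anion by a carbonyl group, as in the annulation of arynes with ortho-hydroxyaryl ketones and esters. Ring C is closed by 6-exo-trig attack of the aryl anion on the carbonyl carbon, the O1–C8a bond having been formed intermolecularly just before. The new C4 carbinol centre is not controlled and need not be, because step 10 takes both epimers through one planar cation; C2 keeps the configuration set in step 5 because its C–O bond is never broken. The selectivity that matters is the regiochemistry of addition to the aryne: the C5 chlorine distorts and polarises the aryne so that the nucleophile enters meta to it and the negative charge develops ortho to it, and this should outweigh the weak opposite bias of the 7-benzyloxy group. THF is chosen over acetonitrile so that the aryl anion meets no acidic solvent proton, 18-crown-6 lets the aryne form at 0 °C where retro-aldol cleavage of the alkoxide is slow, and the 3-O-benzyl group keeps the only other hydroxyl out of the reaction. The acid-sensitive carbinol is passed to step 10 after filtration through base-washed silica.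

**Step 10**
Reactants: 18 (2S)-7-(benzyloxy)-2-[4-(benzyloxy)phenyl]-5-chloro-4-(hexa-O-benzyl-epigallocatechin-8-yl)chroman-4-ol
Product: 19 (2S,4R)-7-(benzyloxy)-2-[4-(benzyloxy)phenyl]-5-chloro-4-(hexa-O-benzyl-epigallocatechin-8-yl)chromane (2,4-cis)
Conditions: Et3SiH, CF3CO2H, CH2Cl2, −40 → 0 °C
Reagents that add atoms: none
Why: Ionic hydrogenation; the tertiary, doubly benzylic carbinol ionises readily because the cation is stabilised by the 7-benzyloxy group and the trioxygenated ring D, so a Brønsted acid is enough and the C2–O1 bonds are not put at risk by a strong Lewis acid. Hydride should add pseudo-axially to the sofa-shaped cation on the face carrying the axial H2, anti to the equatorial C2 aryl group, which places the two aryl groups cis; 4R here is the same spatial arrangement as 4S in 20, the descriptor changing only because chlorine raises the rank of C4a.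

**Step 11**
Reactants: 19 (2S,4R)-7-(benzyloxy)-2-[4-(benzyloxy)phenyl]-5-chloro-4-(hexa-O-benzyl-epigallocatechin-8-yl)chromane
Product: 20 (2R,3R)-8-[(2S,4S)-7-hydroxy-2-(4-hydroxyphenyl)chroman-4-yl]-2-(3,4,5-trihydroxyphenyl)chromane-3,5,7-triol
Conditions: H2 (1 atm), Pd(OH)2/C, THF–MeOH, rt; then Et3N, H2, rt; AcOH before filtration under argon
Reagents that add atoms: none
Why: Hydrogenolysis of the eight benzyl ethers followed, in the same flask, by base-promoted hydrodechlorination of the aryl chloride. The amine is added only after debenzylation because amines slow benzyl ether cleavage, and the mixture is acidified before exposure to air to protect the pyrogallol ring.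

## Compound list

1 | (−)-epigallocatechin, (2R,3R)-2-(3,4,5-trihydroxyphenyl)chromane-3,5,7-triol | Oc1cc(O)c2c(c1)O[C@H](c1cc(O)c(O)c(O)c1)[C@H](O)C2 | starting material
2 | (2R,3R)-5,7-bis(benzyloxy)-2-[3,4,5-tris(benzyloxy)phenyl]chroman-3-ol | c1c(OCc2ccccc2)cc(OCc2ccccc2)c2c1O[C@H](c1cc(OCc3ccccc3)c(OCc3ccccc3)c(OCc3ccccc3)c1)[C@H](O)C2 | intermediate
3 | (2R,3R)-3,5,7-tris(benzyloxy)-2-[3,4,5-tris(benzyloxy)phenyl]chromane | c1c(OCc2ccccc2)cc(OCc2ccccc2)c2c1O[C@H](c1cc(OCc3ccccc3)c(OCc3ccccc3)c(OCc3ccccc3)c1)[C@H](OCc1ccccc1)C2 | intermediate
4 | (2R,3R)-3,5,7-tris(benzyloxy)-8-bromo-2-[3,4,5-tris(benzyloxy)phenyl]chromane | Brc1c(OCc2ccccc2)cc(OCc2ccccc2)c2c1O[C@H](c1cc(OCc3ccccc3)c(OCc3ccccc3)c(OCc3ccccc3)c1)[C@H](OCc1ccccc1)C2 | intermediate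
5 | 8-lithio derivative of 3 (aryllithium at C8) | [Li]c1c(OCc2ccccc2)cc(OCc2ccccc2)c2c1O[C@H](c1cc(OCc3ccccc3)c(OCc3ccccc3)c(OCc3ccccc3)c1)[C@H](OCc1ccccc1)C2 | intermediate
6 | 1-{(2R,3R)-3,5,7-tris(benzyloxy)-2-[3,4,5-tris(benzyloxy)phenyl]chroman-8-yl}ethan-1-one | CC(=O)c1c(OCc2ccccc2)cc(OCc2ccccc2)c2c1O[C@H](c1cc(OCc3ccccc3)c(OCc3ccccc3)c(OCc3ccccc3)c1)[C@H](OCc1ccccc1)C2 | intermediate
7 | 4-(benzyloxy)benzaldehyde | O=Cc1ccc(OCc2ccccc2)cc1 | starting material
8 | enol diisopinocampheylborinate of 6, isopinocampheyl groups from (−)-α-pinene | C=C(OB([C@H]1C[C@H]2C[C@@H]([C@@H]1C)C2(C)C)[C@H]1C[C@H]2C[C@@H]([C@@H]1C)C2(C)C)c1c(OCc2ccccc2)cc(OCc2ccccc2)c2c1O[C@H](c1cc(OCc3ccccc3)c(OCc3ccccc3)c(OCc3ccccc3)c1)[C@H](OCc1ccccc1)C2 | intermediate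
9 | (S)-3-[4-(benzyloxy)phenyl]-3-hydroxy-1-{(2R,3R)-3,5,7-tris(benzyloxy)-2-[3,4,5-tris(benzyloxy)phenyl]chroman-8-yl}propan-1-one | c1ccccc1COc1ccc([C@@H](O)CC(=O)c2c(OCc3ccccc3)cc(OCc3ccccc3)c3c2O[C@H](c2cc(OCc4ccccc4)c(OCc4ccccc4)c(OCc4ccccc4)c2)[C@H](OCc2ccccc2)C3)cc1 | intermediate
10 | 4-(benzyloxy)phenol | Oc1ccc(OCc2ccccc2)cc1 | starting material
11 | 4-(benzyloxy)-2-chlorophenol | Oc1ccc(OCc2ccccc2)cc1Cl | intermediate
12 | 4-(benzyloxy)-2-bromo-6-chlorophenol | Oc1c(Br)cc(OCc2ccccc2)cc1Cl | intermediate
13 | [4-(benzyloxy)-2-bromo-6-chlorophenoxy]trimethylsilane | C[Si](C)(C)Oc1c(Br)cc(OCc2ccccc2)cc1Cl | intermediate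
14 | lithium 4-(benzyloxy)-2-chloro-6-(trimethylsilyl)phenolate | [Li+].[O-]c1c(Cl)cc(OCc2ccccc2)cc1[Si](C)(C)C | intermediate
15 | 4-(benzyloxy)-2-chloro-6-(trimethylsilyl)phenyl trifluoromethanesulfonate | C[Si](C)(C)c1cc(OCc2ccccc2)cc(Cl)c1OS(=O)(=O)C(F)(F)F | intermediate
16 | 5-(benzyloxy)-3-chlorobenzyne (5-(benzyloxy)-3-chloro-1,2-didehydrobenzene) | ClC1=CC(OCc2ccccc2)=CC#C1 | intermediate
17 | caesium aryl species: 3-O-[5-(benzyloxy)-3-chlorophenyl] ether of 9 with the carbanion at the ring carbon between oxygen and chlorine (future C4a) | c1ccccc1COc1ccc([C@@H](Oc2cc(OCc3ccccc3)cc(Cl)[c-]2)CC(=O)c2c(OCc3ccccc3)cc(OCc3ccccc3)c3c2O[C@H](c2cc(OCc4ccccc4)c(OCc4ccccc4)c(OCc4ccccc4)c2)[C@H](OCc2ccccc2)C3)cc1.[Cs+] | intermediate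
18 | (2S)-7-(benzyloxy)-2-[4-(benzyloxy)phenyl]-5-chloro-4-{(2R,3R)-3,5,7-tris(benzyloxy)-2-[3,4,5-tris(benzyloxy)phenyl]chroman-8-yl}chroman-4-ol, both C4 epimers | c1ccccc1COc1ccc([C@@H]2CC(O)(c3c(OCc4ccccc4)cc(OCc4ccccc4)c4c3O[C@H](c3cc(OCc5ccccc5)c(OCc5ccccc5)c(OCc5ccccc5)c3)[C@H](OCc3ccccc3)C4)c3c(Cl)cc(OCc4ccccc4)cc3O2)cc1 | intermediate
19 | (2R,3R)-3,5,7-tris(benzyloxy)-8-{(2S,4R)-7-(benzyloxy)-2-[4-(benzyloxy)phenyl]-5-chlorochroman-4-yl}-2-[3,4,5-tris(benzyloxy)phenyl]chromane, upper unit 2,4-cis | c1ccccc1COc1ccc([C@@H]2C[C@H](c3c(OCc4ccccc4)cc(OCc4ccccc4)c4c3O[C@H](c3cc(OCc5ccccc5)c(OCc5ccccc5)c(OCc5ccccc5)c3)[C@H](OCc3ccccc3)C4)c3c(Cl)cc(OCc4ccccc4)cc3O2)cc1 | intermediate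
20 | (2R,3R)-8-[(2S,4S)-7-hydroxy-2-(4-hydroxyphenyl)chroman-4-yl]-2-(3,4,5-trihydroxyphenyl)chromane-3,5,7-triol | Oc1ccc([C@@H]2C[C@H](c3c(O)cc(O)c4c3O[C@H](c3cc(O)c(O)c(O)c3)[C@H](O)C4)c3ccc(O)cc3O2)cc1 | target

## Step count and least certain steps

Total step count: 11. Longest linear sequence: 8 steps (steps 1, 2, 3, 4, 5, 9, 10 and 11); steps 6 to 8 form the three-step branch to 15.

**Step 9 (key step, proposed new method).**
- What may go wrong: retro-aldol cleavage of the alkoxide of 9 before it meets the aryne; protonation of the aryl anion 17 (by bifluoride, by a second molecule of 9 or by the α-CH2 of the ketone), which stops at the open-chain aryl ether; loss of chloride from the ortho-chloroaryl anion to give a second aryne. Ring closure has to win against all three, and the tether is flexible, unlike the rigid ortho-hydroxyaryl ketones of the precedent.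
- Fallback (known chemistry, sets out from 4, returns at 20): bromide 4 is lithiated to 5 as in step 4, transmetallated with CeCl3 to suppress enolisation, and added to (2S)-7-(benzyloxy)-2-[4-(benzyloxy)phenyl]chroman-4-one F1. F1 is available by divalent-palladium-catalysed enantioselective conjugate addition of 4-(benzyloxy)phenylboronic acid to 7-(benzyloxy)chromone [Pd(OCOCF3)2, chiral pyridine–oxazoline ligand of the antipode that gives the 2S series]. Aryl-metal addition to a flavan-4-one is an established way to make a C4–C8 bond and should give the chlorine-free tertiary carbinol F2. Acid-catalysed dehydration of F2 (pyridinium p-toluenesulfonate, toluene) should give the 4-arylflav-3-ene F3. Hydrogenation over Pd(OH)2/C then adds hydrogen to the C3–C4 double bond from the face away from the C2 aryl group and removes the eight benzyl groups, giving 20.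

**Step 5.**
- What may go wrong: insufficient facial selectivity in the aldol, because enol diisopinocampheylborinates of methyl ketones are only moderately selective and the lower-unit stereocentres are too remote to reinforce them; separation of the two carbinol epimers may also be laborious.
- Fallback (sets out from 6 and 7, returns at 9): Claisen–Schmidt condensation (KOH, EtOH–THF) gives the (E)-chalcone F4. CuCl/NaOt-Bu with a chiral ferrocenyl bisphosphine, B2pin2 and MeOH in THF adds boron to the β-carbon under ligand control to give the β-boryl ketone F5. NaBO3·4H2O oxidises the C–B bond with retention to 9.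

**Step 10.**
- What may go wrong: poor facial selectivity of hydride delivery to the C4 cation, because the twisted ring D substituent and the peri chlorine shield both faces; opening of the C2–O1 bond by the acid with loss of C2 integrity or over-reduction.
- Fallback (sets out from 18, returns at 20): 18 is dehydrated (pyridinium p-toluenesulfonate, toluene) to the 5-chloro-4-arylflav-3-ene F6. Hydrogenation over Pd(OH)2/C, with Et3N added in a second stage, delivers both hydrogens syn to the face opposite the C2 aryl group, which is the known route to 2,4-cis-4-arylflavans. The same operation removes the benzyl groups and chlorine, so 20 is reached in the same number of steps.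

**Step 11.**
- What may go wrong: incomplete hydrogenolysis of the hindered, electron-rich C–Cl bond; slowing of benzyl ether cleavage by the amine; hydrogenolysis of the benzylic C2–O1 bonds if the conditions are forced.
- Fallback (sets out from 19, returns at 20): chlorine is removed first in solution by oxidative addition to a zerovalent palladium–phosphine catalyst and formate reduction [Pd(OAc)2, a bulky biarylphosphine, HCO2Na, DMF, 80 °C]. This does not depend on adsorption of the crowded arene on a metal surface and leaves benzyl ethers intact. The resulting chlorine-free octabenzyl ether F7 is then debenzylated by hydrogenolysis over Pd(OH)2/C without amine.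

## Further compounds

F1 | step 9 | (2S)-7-(benzyloxy)-2-[4-(benzyloxy)phenyl]chroman-4-one | c1ccccc1COc1ccc([C@@H]2CC(=O)c3ccc(OCc4ccccc4)cc3O2)cc1
F2 | step 9 | (2S)-7-(benzyloxy)-2-[4-(benzyloxy)phenyl]-4-(hexa-O-benzyl-epigallocatechin-8-yl)chroman-4-ol, C4 unassigned | c1ccccc1COc1ccc([C@@H]2CC(O)(c3c(OCc4ccccc4)cc(OCc4ccccc4)c4c3O[C@H](c3cc(OCc5ccccc5)c(OCc5ccccc5)c(OCc5ccccc5)c3)[C@H](OCc3ccccc3)C4)c3ccc(OCc4ccccc4)cc3O2)cc1
F3 | step 9 | (2S)-7-(benzyloxy)-2-[4-(benzyloxy)phenyl]-4-(hexa-O-benzyl-epigallocatechin-8-yl)-2H-chromene | c1ccccc1COc1ccc([C@@H]2C=C(c3c(OCc4ccccc4)cc(OCc4ccccc4)c4c3O[C@H](c3cc(OCc5ccccc5)c(OCc5ccccc5)c(OCc5ccccc5)c3)[C@H](OCc3ccccc3)C4)c3ccc(OCc4ccccc4)cc3O2)cc1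
F4 | step 5 | (E)-3-[4-(benzyloxy)phenyl]-1-(hexa-O-benzyl-epigallocatechin-8-yl)prop-2-en-1-one | O=C(/C=C/c1ccc(OCc2ccccc2)cc1)c1c(OCc2ccccc2)cc(OCc2ccccc2)c2c1O[C@H](c1cc(OCc3ccccc3)c(OCc3ccccc3)c(OCc3ccccc3)c1)[C@H](OCc1ccccc1)C2
F5 | step 5 | (S)-3-[4-(benzyloxy)phenyl]-3-(4,4,5,5-tetramethyl-1,3,2-dioxaborolan-2-yl)-1-(hexa-O-benzyl-epigallocatechin-8-yl)propan-1-one | c1ccccc1COc1ccc([C@@H](B2OC(C)(C)C(C)(C)O2)CC(=O)c2c(OCc3ccccc3)cc(OCc3ccccc3)c3c2O[C@H](c2cc(OCc4ccccc4)c(OCc4ccccc4)c(OCc4ccccc4)c2)[C@H](OCc2ccccc2)C3)cc1
F6 | step 10 | (2S)-7-(benzyloxy)-2-[4-(benzyloxy)phenyl]-5-chloro-4-(hexa-O-benzyl-epigallocatechin-8-yl)-2H-chromene | c1ccccc1COc1ccc([C@@H]2C=C(c3c(OCc4ccccc4)cc(OCc4ccccc4)c4c3O[C@H](c3cc(OCc5ccccc5)c(OCc5ccccc5)c(OCc5ccccc5)c3)[C@H](OCc3ccccc3)C4)c3c(Cl)cc(OCc4ccccc4)cc3O2)cc1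
F7 | step 11 | (2R,3R)-3,5,7-tris(benzyloxy)-8-{(2S,4S)-7-(benzyloxy)-2-[4-(benzyloxy)phenyl]chroman-4-yl}-2-[3,4,5-tris(benzyloxy)phenyl]chromane | c1ccccc1COc1ccc([C@@H]2C[C@H](c3c(OCc4ccccc4)cc(OCc4ccccc4)c4c3O[C@H](c3cc(OCc5ccccc5)c(OCc5ccccc5)c(OCc5ccccc5)c3)[C@H](OCc3ccccc3)C4)c3ccc(OCc4ccccc4)cc3O2)cc1
A1 | alternative 1 | 8-vinyl-hexa-O-benzyl-(−)-epigallocatechin | C=Cc1c(OCc2ccccc2)cc(OCc2ccccc2)c2c1O[C@H](c1cc(OCc3ccccc3)c(OCc3ccccc3)c(OCc3ccccc3)c1)[C@H](OCc1ccccc1)C2
A2 | alternative 1 | 4-(benzyloxy)-1-bromo-2-(methoxymethoxy)benzene | COCOc1cc(OCc2ccccc2)ccc1Br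
A3 | alternative 1 | 1-methoxy-1,3,3-triarylpropane with the triaryl-substituted carbon (future C4) set and the methoxy carbon as both epimers | COC(c1ccc(OCc4ccccc4)cc1)C[C@H](c5c(OCc6ccccc6)cc(OCc6ccccc6)c7c5O[C@H](c5cc(OCc6ccccc6)c(OCc6ccccc6)c(OCc6ccccc6)c5)[C@H](OCc5ccccc5)C7)c3ccc(OCc4ccccc4)cc3OCOC
A4 | alternative 2 | 2,4-cis-7-(benzyloxy)-2-[4-(benzyloxy)phenyl]-4-[(triisopropylsilyloxy)ethynyl]chromane | c1ccccc1COc1ccc([C@@H]2C[C@H](C#CO[Si](C(C)C)(C(C)C)C(C)C)c3ccc(OCc4ccccc4)cc3O2)cc1
A5 | alternative 2 | 3-(benzyloxy)-4-[(E)-3-(3,4,5-tris(benzyloxy)phenyl)prop-2-en-1-yl]cyclobut-2-en-1-one | O=C1C=C(OCc2ccccc2)C1C/C=C/c1cc(OCc2ccccc2)c(OCc2ccccc2)c(OCc2ccccc2)c1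
A6 | alternative 2 | flavan bearing at C4 a 2-hydroxy-6-(triisopropylsilyloxy)-4-(benzyloxy)-3-cinnamylphenyl ring | c4ccccc4COc1ccc([C@@H]2C[C@H](c5c(O[Si](C(C)C)(C(C)C)C(C)C)cc(OCc6ccccc6)c(C/C=C/c6cc(OCc7ccccc7)c(OCc7ccccc7)c(OCc7ccccc7)c6)c5O)c3ccc(OCc4ccccc4)cc3O2)cc1
A7 | alternative 3 | 2,4-cis flavan bearing at C4 a 2,4-bis(benzyloxy)phenyl ring whose 6-oxygen carries the 1-[3,4,5-tris(benzyloxy)phenyl]-2,3-epoxypropyl group | c1ccccc1COc1ccc([C@@H]2C[C@H](c3c(OCc4ccccc4)cc(OCc4ccccc4)cc3O[C@H](c3cc(OCc4ccccc4)c(OCc4ccccc4)c(OCc4ccccc4)c3)[C@H]3CO3)c3ccc(OCc4ccccc4)cc3O2)cc1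
A8 | alternative 3 | hepta-O-benzyl ether of 20 with the lower 3-hydroxyl free | c4ccccc4COc1ccc([C@@H]2C[C@H](c5c(OCc6ccccc6)cc(OCc6ccccc6)c7c5O[C@H](c5cc(OCc6ccccc6)c(OCc6ccccc6)c(OCc6ccccc6)c5)[C@H](O)C7)c3ccc(OCc4ccccc4)cc3O2)cc1
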